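A direct plan would make both rings from one cyclohexane-1,3-dione (malonate–enone Michael/Dieckmann annulation), aromatized to methyl 2,4-dihydroxy-5,6-dimethylbenzoate A1.
Part of A1 would be converted into the ring B phenol methyl 4-hydroxy-2-methoxy-3,5,6-trimethylbenzoate A2 and part into 2,4-bis(benzyloxy)-5,6-dimethylbenzoic acid A3; A2 and A3 would be esterified, debenzylated to the formyl-free depside methyl 4-[(2,4-dihydroxy-5,6-dimethylbenzoyl)oxy]-2-methoxy-3,5,6-trimethylbenzoate A4, and A4 would be formylated last.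
Its weakest steps would be:
- the aromatization with bromine, which over-brominates and needs a hydrogenolysis only to remove the extra halogen; together with a two-step C-methylation and five protecting-group operations this is many steps for no gain;
- the esterification of the 2,6-disubstituted benzoic acid A3 with the 2,6-dimethylphenol A2, in which both partners are hindered;
- the closing TiCl4/Cl2CHOMe formylation of A4, a hard Lewis acid on the most precious intermediate that endangers the aryl ester and the chelating methoxy ester.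

Plan of the new route. Ring A is cut at C1–C2, C3–C4 and C4–C5 (and at C1–C6, which arises in a Wolff shift) into a siloxyalkyne (C2, C3 and the masked CHO) and the α-diazo-β-ketoester obtained by acylating the ring B phenol with tigloylketene; ring B is cut likewise into 1-methoxypropyne and the corresponding methyl ester. Ring B arises first, the depside C–O bond is made on an open-chain β-keto ester, and ring A is grown last around that ester. Enabling feature: in both rings C4–OH is para to the ester-bearing C1, C2 bears oxygen, C3 one carbon and C5/C6 methyls, which maps onto ketene C=O, ynol ether, ketene α-carbon and the but-2-en-2-yl group of tiglic acid. Hence there is no bromination/debromination, no esterification of a hindered aryl acid, no benzyl group and no Lewis-acid formylation.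

Key step: step 9

Remark: the target is achiral; the (E)-alkene of the tigloyl unit is the only stereo element carried and is consumed on aromatization; compounds 3, 10, 12, 24 and 26 would be transient racemates.

Step 1
Reactants: 1 (E)-2-methylbut-2-enoyl chloride (tigloyl chloride); 2 potassium 3-methoxy-3-oxopropanoate (potassium methyl malonate)
Product: 4 methyl (E)-4-methyl-3-oxohex-4-enoate, via acylmalonic acid 3 (not isolated)
Conditions: 2 (2.1 equiv), MgCl2 (2.5 equiv), Et3N (3.2 equiv), MeCN, 10 °C to rt; then 1 (1.0 equiv, added slowly), rt, 12 h; 1 M aq. HCl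
Reagents that add atoms: none
Why: C-acylation of the magnesium enolate of the malonate half ester by the acid chloride, followed by decarboxylation of acylmalonic acid 3 on acidic work-up, is the standard malonate half-ester synthesis of β-keto esters, and the trisubstituted tiglate double bond resists conjugate addition and keeps its E geometry.

Step 2
Reactants: 4 methyl (E)-4-methyl-3-oxohex-4-enoate
Product: 5 methyl (E)-2-diazo-4-methyl-3-oxohex-4-enoate
Conditions: 4-AcNHC6H4SO2N3 (1.1 equiv), Et3N (1.5 equiv), MeCN, 0 °C to rt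
Reagents that add atoms: 4-acetamidobenzenesulfonyl azide, CC(=O)Nc1ccc(cc1)S(=O)(=O)N=[N+]=[N-]
Why: Regitz diazo transfer to the doubly activated methylene of a β-keto ester is reliable and leaves the enone untouched.

Step 3
Reactants: 6 2-chloro-1,1-dimethoxyethane
Product: 8 1-methoxyprop-1-yne, via sodium methoxyethynide 7 (not isolated)
Conditions: NaNH2 (3.1 equiv), liq. NH3, −33 °C; then MeI (1.0 equiv), −40 °C; distillation
Reagents that add atoms: iodomethane, CI
Why: Twofold amide-induced elimination (methanol, then HCl) gives the alkoxyacetylide, which is C-methylated in situ, the standard preparation of 1-alkoxy-1-alkynes.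

Step 4
Reactants: 5 methyl (E)-2-diazo-4-methyl-3-oxohex-4-enoate; 8 1-methoxyprop-1-yne
Product: 13 methyl 4-hydroxy-2-methoxy-3,5,6-trimethylbenzoate, via vinylketene 9 (not isolated), via vinylcyclobutenone 10 (not isolated), via dienylketene 11 (not isolated), via cyclohexadienone 12 (not isolated)
Conditions: 8 (2.5 equiv), ClCH2CH2Cl, hν (365 nm), 20 °C, sealed vessel; then 80 °C
Reagents that add atoms: none
Why: Proposed new method: photochemical Wolff rearrangement of 5 (butenyl shift) should give the (methoxycarbonyl)vinylketene 9, which ynol ether 8 attacks through its methyl-bearing carbon to give cyclobutenone 10 by [2+2] cycloaddition, and 4π-opening to 11, 6π-electrocyclization to 12 and enolization would then deliver the hexasubstituted phenol 13 with OH, Me, OMe, CO2Me, Me, Me in the required order around the ring; the closest known reaction type is the Danheiser benzannulation of α′-diazo enones with alkoxyalkynes, from which this differs only by the ester on the ketene α-carbon, and the run on this cheap substrate also tests the key step.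

Step 5
Reactants: 1 (E)-2-methylbut-2-enoyl chloride (tigloyl chloride); 14 2,2-dimethyl-1,3-dioxane-4,6-dione (Meldrum's acid)
Product: 15 5-[(E)-1-hydroxy-2-methylbut-2-en-1-ylidene]-2,2-dimethyl-1,3-dioxane-4,6-dione
Conditions: pyridine (2.2 equiv), CH2Cl2, 0 °C to rt; 1 M HCl wash; used crude
Reagents that add atoms: none
Why: C-acylation of the acidic methylene of Meldrum's acid by the acid chloride gives the enolized acyl Meldrum's acid, and the trisubstituted tiglate double bond resists conjugate addition and keeps its E geometry.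

Step 6
Reactants: 13 methyl 4-hydroxy-2-methoxy-3,5,6-trimethylbenzoate; 15 5-[(E)-1-hydroxy-2-methylbut-2-en-1-ylidene]-2,2-dimethyl-1,3-dioxane-4,6-dione
Product: 17 methyl 2-methoxy-3,5,6-trimethyl-4-{[(E)-4-methyl-3-oxohex-4-enoyl]oxy}benzoate, via acylketene 16 (not isolated)
Conditions: 15 (1.3 equiv, added slowly), toluene, 110 °C
Reagents that add atoms: none
Why: Thermal retro-[4+2] fragmentation of acyl Meldrum's acid 15 (loss of acetone and CO2) should give acylketene 16, and its capture by a phenol is a pseudopericyclic addition with an early, sterically undemanding transition state, so the two ortho methyl groups of 13 should be tolerated (known synthesis of aryl β-keto esters from acyl Meldrum's acids).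

Step 7
Reactants: 17 methyl 2-methoxy-3,5,6-trimethyl-4-{[(E)-4-methyl-3-oxohex-4-enoyl]oxy}benzoate
Product: 18 methyl 4-{[(E)-2-diazo-4-methyl-3-oxohex-4-enoyl]oxy}-2-methoxy-3,5,6-trimethylbenzoate
Conditions: 4-AcNHC6H4SO2N3 (1.1 equiv), Et3N (1.5 equiv), MeCN, 0 °C
Reagents that add atoms: 4-acetamidobenzenesulfonyl azide, CC(=O)Nc1ccc(cc1)S(=O)(=O)N=[N+]=[N-]
Why: Regitz diazo transfer to the β-keto ester methylene, with the aryl and methyl esters inert to Et3N in MeCN at 0 °C.

Step 8
Reactants: 19 3,3-diethoxyprop-1-yne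
Product: 22 [(3,3-diethoxyprop-1-yn-1-yl)oxy]tri(propan-2-yl)silane, via lithium acetylide 20 (not isolated), via lithium ynolate 21 (not isolated)
Conditions: LiN(SiMe3)2 (1.05 equiv), THF, −78 °C; t-BuOOLi (from t-BuOOH and LiN(SiMe3)2, 1.1 equiv), −78 to 0 °C; then i-Pr3SiOSO2CF3 (1.1 equiv), −78 to 0 °C
Reagents that add atoms: tert-butyl hydroperoxide, CC(C)(C)OO; triisopropylsilyl trifluoromethanesulfonate, CC(C)[Si](OS(=O)(=O)C(F)(F)F)(C(C)C)C(C)C
Why: Electrophilic oxygen transfer from lithium tert-butyl peroxide to acetylide 20 gives ynolate 21, which the bulky silyl triflate traps on oxygen (known preparation of siloxyalkynes from terminal alkynes), and the diethyl acetal is stable to base.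

Step 9
Reactants: 18 methyl 4-{[(E)-2-diazo-4-methyl-3-oxohex-4-enoyl]oxy}-2-methoxy-3,5,6-trimethylbenzoate; 22 [(3,3-diethoxyprop-1-yn-1-yl)oxy]tri(propan-2-yl)silane
Product: 27 methyl 4-({3-(diethoxymethyl)-4-hydroxy-5,6-dimethyl-2-[tri(propan-2-yl)silyloxy]benzoyl}oxy)-2-methoxy-3,5,6-trimethylbenzoate, via vinylketene 23 (not isolated), via vinylcyclobutenone 24 (not isolated), via dienylketene 25 (not isolated), via cyclohexadienone 26 (not isolated)
Conditions: 22 (1.5 equiv), ClCH2CH2Cl (0.1 M), hν (365 nm), 20 °C; then 80 °C; chromatography on Et3N-deactivated silica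
Reagents that add atoms: none
Why: Proposed new method: excitation of the diazo chromophore of 18 at 365 nm should expel N2 with 1,2-shift of the but-2-en-2-yl group (Wolff rearrangement) to the (aryloxycarbonyl)vinylketene 23, whose carbonyl carbon is attacked by the nucleophilic, acetal-bearing carbon of the polarized siloxyalkyne 22, and C–C collapse of the zwitterion closes the four-membered ring of cyclobutenone 24 ([2+2] mode). Thermal 4π-electrocyclic opening of 24 (reversible, so the isomer with the butenyl group cis to the new ketene is drained) gives dienylketene 25, which closes ring A by 6π-electrocyclization forming C4–C5 to dienone 26, and enolization gives phenol 27. The closest known reaction type is the photochemical (second-generation) Danheiser benzannulation of α′-diazo enones with siloxyalkynes, together with the [2+2] cycloadditions of alkoxycarbonylketenes; what is new is the ester on the ketene α-carbon, which here is the depside ester itself. No stereocenter is formed in the product, and the quaternary carbon of 24 and the sp3 carbon of 26 are erased on aromatization. The regiochemistry that places the masked formyl carbon between the two oxygens is secured by the polarity of the ynol ether, and the required C- over O-closure of the zwitterion (the ester carbonyl could give a 4-pyranone) is favoured because an ester carbonyl is a poor heterodiene terminus and only the carbocyclic channel ends irreversibly in an arene. The 365 nm light is absorbed only by the diazo ketoester, and ring B, which has no free ortho or para position, cannot undergo photo-Fries rearrangement.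

Step 10
Reactants: 27 methyl 4-({3-(diethoxymethyl)-4-hydroxy-5,6-dimethyl-2-[tri(propan-2-yl)silyloxy]benzoyl}oxy)-2-methoxy-3,5,6-trimethylbenzoate
Product: 29 methyl 4-[(3-formyl-2,4-dihydroxy-5,6-dimethylbenzoyl)oxy]-2-methoxy-3,5,6-trimethylbenzoate, via phenol acetal 28 (not isolated)
Conditions: Bu4NF (1.2 equiv), AcOH (1.5 equiv), THF, 0 °C; then 1 M aq. HCl, THF, rt
Reagents that add atoms: water, O
Why: Fluoride cleaves the aryl silyl ether while AcOH buffering keeps the liberated phenoxide from attacking the depside ester, and dilute acid then hydrolyses the acetal, assisted by the two ortho hydroxyls and driven by the doubly hydrogen-bonded salicylaldehyde, so that no Lewis acid touches the depside.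

## Compound list

1 | (E)-2-methylbut-2-enoyl chloride (tigloyl chloride) | C/C=C(\C)C(Cl)=O | starting material
2 | potassium 3-methoxy-3-oxopropanoate (potassium methyl malonate) | [K+].[O-]C(=O)CC(=O)OC | starting material
3 | (E)-2-(methoxycarbonyl)-4-methyl-3-oxohex-4-enoic acid (acylmalonic acid, formed as its magnesium chelate, racemic, not isolated) | COC(=O)C(C(=O)O)C(=O)/C(C)=C/C | intermediate
4 | methyl (E)-4-methyl-3-oxohex-4-enoate | COC(=O)CC(=O)/C(C)=C/C | intermediate
5 | methyl (E)-2-diazo-4-methyl-3-oxohex-4-enoate | COC(=O)C(=[N+]=[N-])C(=O)/C(C)=C/C | intermediate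
6 | 2-chloro-1,1-dimethoxyethane | COC(CCl)OC | starting material
7 | sodium methoxyethynide (not isolated) | [Na+].[C-]#COC | intermediate
8 | 1-methoxyprop-1-yne | CC#COC | intermediate
9 | methyl (3E)-3-methyl-2-(oxomethylidene)pent-3-enoate (vinylketene, not isolated) | COC(=O)C(=C=O)/C(C)=C/C | intermediate
10 | methyl 1-[(E)-but-2-en-2-yl]-2-methoxy-3-methyl-4-oxocyclobut-2-ene-1-carboxylate (racemic, not isolated) | COC(=O)C1(/C(C)=C/C)C(OC)=C(C)C1=O | intermediate
11 | methyl (2Z)-2-[(E)-but-2-en-2-yl]-3-methoxy-4-methyl-5-oxopenta-2,4-dienoate (dienylketene, not isolated) | O=C=C(C)/C(OC)=C(\C(C)=C\C)C(=O)OC | intermediate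
12 | methyl 6-methoxy-2,3,5-trimethyl-4-oxocyclohexa-1,5-diene-1-carboxylate (racemic, not isolated) | COC(=O)C1=C(C)C(C)C(=O)C(C)=C1OC | intermediate
13 | methyl 4-hydroxy-2-methoxy-3,5,6-trimethylbenzoate | COC(=O)c1c(C)c(C)c(O)c(C)c1OC | intermediate
14 | 2,2-dimethyl-1,3-dioxane-4,6-dione (Meldrum's acid) | CC1(C)OC(=O)CC(=O)O1 | starting material
15 | 5-[(E)-1-hydroxy-2-methylbut-2-en-1-ylidene]-2,2-dimethyl-1,3-dioxane-4,6-dione | C/C=C(\C)C(O)=C1C(=O)OC(C)(C)OC1=O | intermediate
16 | (4E)-4-methylhexa-1,4-diene-1,3-dione (tigloylketene, not isolated) | C/C=C(\C)C(=O)C=C=O | intermediate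
17 | methyl 2-methoxy-3,5,6-trimethyl-4-{[(E)-4-methyl-3-oxohex-4-enoyl]oxy}benzoate | COC(=O)c1c(C)c(C)c(OC(=O)CC(=O)/C(C)=C/C)c(C)c1OC | intermediate
18 | methyl 4-{[(E)-2-diazo-4-methyl-3-oxohex-4-enoyl]oxy}-2-methoxy-3,5,6-trimethylbenzoate | COC(=O)c1c(C)c(C)c(OC(=O)C(=[N+]=[N-])C(=O)/C(C)=C/C)c(C)c1OC | intermediate
19 | 3,3-diethoxyprop-1-yne | CCOC(OCC)C#C | starting material
20 | lithium 3,3-diethoxyprop-1-yn-1-ide (not isolated) | [Li+].[C-]#CC(OCC)OCC | intermediate
21 | lithium 3,3-diethoxyprop-1-yn-1-olate (not isolated) | [Li+].[O-]C#CC(OCC)OCC | intermediate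
22 | [(3,3-diethoxyprop-1-yn-1-yl)oxy]tri(propan-2-yl)silane | CCOC(OCC)C#CO[Si](C(C)C)(C(C)C)C(C)C | intermediate
23 | methyl 2-methoxy-3,5,6-trimethyl-4-{[(3E)-3-methyl-2-(oxomethylidene)pent-3-enoyl]oxy}benzoate (vinylketene, not isolated) | COC(=O)c1c(C)c(C)c(OC(=O)C(=C=O)/C(C)=C/C)c(C)c1OC | intermediate
24 | methyl 4-({1-[(E)-but-2-en-2-yl]-3-(diethoxymethyl)-4-oxo-2-[tri(propan-2-yl)silyloxy]cyclobut-2-ene-1-carbonyl}oxy)-2-methoxy-3,5,6-trimethylbenzoate (racemic, not isolated) | COC(=O)c1c(C)c(C)c(OC(=O)C2(/C(C)=C/C)C(O[Si](C(C)C)(C(C)C)C(C)C)=C(C(OCC)OCC)C2=O)c(C)c1OC | intermediate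
25 | methyl 4-({(2Z)-2-[(E)-but-2-en-2-yl]-4-(diethoxymethyl)-5-oxo-3-[tri(propan-2-yl)silyloxy]penta-2,4-dienoyl}oxy)-2-methoxy-3,5,6-trimethylbenzoate (dienylketene, not isolated) | CCOC(OCC)C(=C=O)/C(O[Si](C(C)C)(C(C)C)C(C)C)=C(\C(C)=C\C)C(=O)Oc1c(C)c(C)c(C(=O)OC)c(OC)c1C | intermediate
26 | methyl 4-({5-(diethoxymethyl)-2,3-dimethyl-4-oxo-6-[tri(propan-2-yl)silyloxy]cyclohexa-1,5-diene-1-carbonyl}oxy)-2-methoxy-3,5,6-trimethylbenzoate (racemic, not isolated) | CCOC(OCC)C1=C(O[Si](C(C)C)(C(C)C)C(C)C)C(C(=O)Oc2c(C)c(C)c(C(=O)OC)c(OC)c2C)=C(C)C(C)C1=O | intermediate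
27 | methyl 4-({3-(diethoxymethyl)-4-hydroxy-5,6-dimethyl-2-[tri(propan-2-yl)silyloxy]benzoyl}oxy)-2-methoxy-3,5,6-trimethylbenzoate | CCOC(OCC)c1c(O)c(C)c(C)c(C(=O)Oc2c(C)c(C)c(C(=O)OC)c(OC)c2C)c1O[Si](C(C)C)(C(C)C)C(C)C | intermediate
28 | methyl 4-{[3-(diethoxymethyl)-2,4-dihydroxy-5,6-dimethylbenzoyl]oxy}-2-methoxy-3,5,6-trimethylbenzoate (not isolated) | CCOC(OCC)c1c(O)c(C)c(C)c(C(=O)Oc2c(C)c(C)c(C(=O)OC)c(OC)c2C)c1O | intermediate
29 | methyl 4-[(3-formyl-2,4-dihydroxy-5,6-dimethylbenzoyl)oxy]-2-methoxy-3,5,6-trimethylbenzoate | COC(=O)c1c(C)c(C)c(OC(=O)c2c(C)c(C)c(O)c(C=O)c2O)c(C)c1OC | target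

Total step count: 10. Longest linear sequence: 7 (steps 1, 2, 4, 6, 7, 9, 10).

Steps most likely to fail:

1. Step 9 (proposed method, key step). Ketene 23 may be diverted before the cyclobutenone forms: closure of the zwitterion through the ester oxygen, ketene dimerization, or capture of the ketene by phenol already formed. The fallback moves the ester from the ketene carbon to the vinyl terminus, where the benzannulation is of the established α′-diazo enone type. Setting out from 13, acid-catalysed aldol condensation of pentan-3-one with glyoxylic acid (H3PO4, 80 °C) would give (E)-3-methyl-4-oxohex-2-enoic acid F1. Esterification of F1 with 13 (N,N′-diisopropylcarbodiimide, 4-(dimethylamino)pyridine, CH2Cl2; only one partner hindered) would give methyl 2-methoxy-3,5,6-trimethyl-4-{[(E)-3-methyl-4-oxohex-2-enoyl]oxy}benzoate F2. Detrifluoroacetylative diazo transfer would begin with C-trifluoroacetylation of the ketone enolate (LiN(SiMe3)2, CF3CO2CH2CF3, THF, −78 °C) to the unisolated racemic methyl 2-methoxy-3,5,6-trimethyl-4-{[(E)-7,7,7-trifluoro-3,5-dimethyl-4,6-dioxohept-2-enoyl]oxy}benzoate F3. Treatment of F3 with CH3SO2N3 and Et3N in aqueous MeCN would give methyl 4-{[(E)-5-diazo-3-methyl-4-oxohex-2-enoyl]oxy}-2-methoxy-3,5,6-trimethylbenzoate F4. Irradiation of F4 with 22 and heating would give the regioisomeric silyl ether methyl 4-({3-(diethoxymethyl)-2-hydroxy-5,6-dimethyl-4-[tri(propan-2-yl)silyloxy]benzoyl}oxy)-2-methoxy-3,5,6-trimethylbenzoate F5 (ketene carbonyl = C2, alkyne carbons = C3 and C4, ketene α-carbon = C5, vinyl carbons = C6 and C1). The conditions of step 10 would bring F5 back to the route at 29.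

2. Step 4 (proposed method). The same diversion of the ester-substituted ketene 9 may occur, aggravated by loss of the volatile ynol ether. The fallback builds the ring without the ester and adds the carboxyl carbon afterwards. Setting out from 1, Me3SiCHN2 (MeCN/THF, 0 °C) would give (E)-1-diazo-3-methylpent-3-en-2-one F6. Irradiation of F6 with 8 and heating (the benzannulation in its established form) would give 3-methoxy-2,5,6-trimethylphenol F7. N-Bromosuccinimide would brominate its single free ring position to 4-bromo-3-methoxy-2,5,6-trimethylphenol F8. Methoxycarbonylation of F8 (Pd(OAc)2, Xantphos, CO, MeOH, Et3N) would return to the route at 13.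

3. Step 6. Capture of acylketene 16 by the doubly ortho-substituted phenol may be slow, so that ketene dimerization takes over. The fallback forms the ester bond with a small acyl bromide and the C–C bond afterwards. Setting out from 13, bromoacetyl bromide and pyridine (CH2Cl2, 0 °C) would give methyl 4-[(bromoacetyl)oxy]-2-methoxy-3,5,6-trimethylbenzoate F9. Reformatsky reaction of F9 with (E)-2-methylbut-2-enal (Zn, THF) would give racemic methyl 4-{[(E)-3-hydroxy-4-methylhex-4-enoyl]oxy}-2-methoxy-3,5,6-trimethylbenzoate F10. Oxidation of the allylic alcohol of F10 with MnO2 would return to the route at 17.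

Further compounds

F1 | step 9 | (E)-3-methyl-4-oxohex-2-enoic acid | CCC(=O)/C(C)=C/C(=O)O
F2 | step 9 | methyl 2-methoxy-3,5,6-trimethyl-4-{[(E)-3-methyl-4-oxohex-2-enoyl]oxy}benzoate | COC(=O)c1c(C)c(C)c(OC(=O)/C=C(\C)C(=O)CC)c(C)c1OC
F3 | step 9 | methyl 2-methoxy-3,5,6-trimethyl-4-{[(E)-7,7,7-trifluoro-3,5-dimethyl-4,6-dioxohept-2-enoyl]oxy}benzoate (racemic, not isolated) | COC(=O)c1c(C)c(C)c(OC(=O)/C=C(\C)C(=O)C(C)C(=O)C(F)(F)F)c(C)c1OC
F4 | step 9 | methyl 4-{[(E)-5-diazo-3-methyl-4-oxohex-2-enoyl]oxy}-2-methoxy-3,5,6-trimethylbenzoate | COC(=O)c1c(C)c(C)c(OC(=O)/C=C(\C)C(=O)C(C)=[N+]=[N-])c(C)c1OC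
F5 | step 9 | methyl 4-({3-(diethoxymethyl)-2-hydroxy-5,6-dimethyl-4-[tri(propan-2-yl)silyloxy]benzoyl}oxy)-2-methoxy-3,5,6-trimethylbenzoate | CCOC(OCC)c1c(O)c(C(=O)Oc2c(C)c(C)c(C(=O)OC)c(OC)c2C)c(C)c(C)c1O[Si](C(C)C)(C(C)C)C(C)C
F6 | step 4 | (E)-1-diazo-3-methylpent-3-en-2-one | C/C=C(\C)C(=O)C=[N+]=[N-]
F7 | step 4 | 3-methoxy-2,5,6-trimethylphenol | COc1cc(C)c(C)c(O)c1C
F8 | step 4 | 4-bromo-3-methoxy-2,5,6-trimethylphenol | COc1c(Br)c(C)c(C)c(O)c1C
F9 | step 6 | methyl 4-[(bromoacetyl)oxy]-2-methoxy-3,5,6-trimethylbenzoate | COC(=O)c1c(C)c(C)c(OC(=O)CBr)c(C)c1OC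
F10 | step 6 | methyl 4-{[(E)-3-hydroxy-4-methylhex-4-enoyl]oxy}-2-methoxy-3,5,6-trimethylbenzoate (racemic) | COC(=O)c1c(C)c(C)c(OC(=O)CC(O)/C(C)=C/C)c(C)c1OC
A1 | direct plan | methyl 2,4-dihydroxy-5,6-dimethylbenzoate | COC(=O)c1c(C)c(C)c(O)cc1O
A2 | direct plan | methyl 4-hydroxy-2-methoxy-3,5,6-trimethylbenzoate | COC(=O)c1c(C)c(C)c(O)c(C)c1OC
A3 | direct plan | 2,4-bis(benzyloxy)-5,6-dimethylbenzoic acid | OC(=O)c1c(C)c(C)c(OCc2ccccc2)cc1OCc1ccccc1
A4 | direct plan | methyl 4-[(2,4-dihydroxy-5,6-dimethylbenzoyl)oxy]-2-methoxy-3,5,6-trimethylbenzoate | COC(=O)c1c(C)c(C)c(OC(=O)c2c(C)c(C)c(O)cc2O)c(C)c1OC
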